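At 15.0 d Monday's target reads 15 % and at 5.00 d Wednesday's reads 24 %, with solid substrate still at 48 % and 38 %.

| flask | solid substrate | partner | temperature | remark | time |
|---|---|---|---|---|---|
| Monday's | 0.27 M | 0.24 M | 20 °C | run made earlier |  |
| Wednesday's | 0.27 M | 0.97 M | 40 °C | run made earlier |  |
| summer | 0.27 M | 0.486 M | 55 °C |  | 4.0 d |
| dawn | 0.27 M | 0.486 M | 25 °C |  | 4.0 d |

| run | time / d | target / % | solid substrate / % |
|---|---|---|---|
| Monday's | 1.25 | 3 | 60 |
| Monday's | 2.08 | 6 | 61 |
| Monday's | 4.00 | 12 | 53 |
| Monday's | 8.00 | 17 | 51 |
| Monday's | 15.0 | 15 | 48 |
| Wednesday's | 1.04 | 20 | 53 |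
| Wednesday's | 2.00 | 21 | 42 |
| Wednesday's | 2.50 | 25 | 42 |
| Wednesday's | 4.00 | 24 | 39 |
| Wednesday's | 5.00 | 24 | 38 |

(each reading ± 2 percentage points)

- solid substrate is a solid; its amount is given per volume of the solution
- at the start none of the solid substrate is in solution
- what has only dissolved of solid substrate counts as not reacted

1. which flask leads in amount of target, in percent of the solid substrate charged ("all alike" within 1.5 percentage points) (summer / dawn / all alike)
2. how much target is there at the end, in percent of the solid substrate charged: summer
3. how much target is there at the end, in percent of the solid substrate charged: dawn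

Book partner as the limiting reagent and keep its ledger. Let B be its concentration and C its charge. Assume target takes partner at a rate proportional to B and waste at a rate proportional to B squared. Each mole of partner at concentration B then goes to target with the share L/(L+B), where L is a constant still to be read. Summing down to zero partner gives target = L ln(1 + C/L). At fixed L and for C well above L, equal factors in C add equal target.

Average the last two readings of each run: Monday gives 16.0 %, Wednesday 24.0 %. So L reads 0.0155 M, the even-split level: the partner concentration at which target and waste take equal shares. Those runs differ in temperature too, so this L is a rough reading; assume the same L at 55 °C and at 25 °C.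

Now open the books for summer and dawn. Charged: 0.486 M. At the start, target's share is 3.09 %. Down to B = L, target takes 0.0431 M. Below L, it takes 0.0107 M. Waste takes the remaining 0.432 M. Commit to 19.9 % in each flask, so all alike. Dawn may still be open at its end: Monday's run, at 20 °C, read 12 % at 4.00 d.

The forecast differs: summer leads, with 23 % for summer and 18 % for dawn, from a chemist who wrote “I can't separate their effects on the plateau”.

The flasks come out all alike: summer 18.7 %, dawn 18.7 %, each 1.2 percentage points below the reckoning.

    2 partner → side product (k = 4.40 × 10⁻⁵ /M/s, Ea = 64.0 kJ/mol)
    solid substrate ⇌ starting material, rate k2*(cs2 - [starting material]) while solid is left; crystals form when [starting material] > cs2 (solubility = 0.0930 M, k = 5.00 × 10⁻⁵ /s)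
    starting material + partner → target (k = 2.60 × 10⁻⁵ /M/s, Ea = 85.0 kJ/mol)
    (constants at 25 °C)

Summer ends with 0 % of its partner and stops at 18.7 % because of the step from two partner to side product: without that step it reaches 100 %. Dawn at 4.00 d still holds 4.0 % of its partner charge, or 0.0195 M. Enter that in the ledger with L: it adds 4.7 points, which reckons dawn at 23.4 % once its partner is spent. Left until 40.0 d, dawn stands at 24.1 %.

(The data come from a simulation from invented constants; the scatter is artificial.)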